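If Saturday's and Tuesday's flasks hold the same charge and differ in the stopping time, I had to ask what still changes after Q has reacted.

| flask | Q | X | remark | time |
|---|---|---|---|---|
| beta | 10 mM | 24 µM | run made earlier |  |
| eta | 40 mM | 24 µM | run made earlier |  |
| zeta | 20 mM | 48 µM | run made earlier |  |
| Saturday's | 20 mM | 24 µM |  | 2.0 min |
| Tuesday's | 20 mM | 24 µM |  | 1.0 min |

| run | time / s | D / % | Q / % |
|---|---|---|---|
| beta | 10.0 | 50 | 47 |
| beta | 20.0 | 74 | 24 |
| beta | 40.0 | 92 | 5 |
| beta | 90.0 | 97 | 0 |
| eta | 12.0 | 59 | 38 |
| eta | 30.0 | 86 | 12 |
| eta | 60.0 | 95 | 4 |
| eta | 90.0 | 99 | 2 |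
| zeta | 10.0 | 64 | 35 |
| zeta | 20.0 | 86 | 12 |
| zeta | 40.0 | 95 | 0 |
| zeta | 90.0 | 101 | 4 |

(standard deviation of a reading: 2 percentage points)

- the average divides the monomer in chains by the number of chains, living and dead together; two radicals that join make one chain
- the earlier runs were read with a standard deviation of 2 percentage points
- the earlier runs do not show the number of chains; that part of a forecast is a guess

- which of the two ends with the longer chains by the average number of monomer units in a chain (living and dead chains, two that joined counted as one) ("neither" if they lie within 10%) (Saturday's / Tuesday's / neither)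
- average number of monomer units in a chain (living and dead chains, two that joined counted as one) at the end, Saturday's
- average number of monomer units in a chain (living and dead chains, two that joined counted as one) at the end, Tuesday's

I read the earlier runs as pseudo-first-order loss of Q, with k as the logarithm of Q charged over Q left, divided by time. The readings gave 0.0714 s⁻¹ in beta and 0.0707 s⁻¹ in eta, though eta held 4.00 times the Q of beta. Zeta, with twice the X, gave 0.106 s⁻¹, a ratio of 1.48 against a square root of 1.41. I took this as radicals formed slowly from X and lost in pairs.

In slow motion, the two flasks begin alike: X starts to break and radicals begin adding Q. With the k of beta, the middle comes early, since the half-life of Q is 9.71 s, shorter than Tuesday's 1.0 min. By my reckoning, 1.38% of the Q remains at Tuesday's stop, so nearly all has reacted. At the end, I expected X to keep adding chains while D hardly grew.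

I therefore carried the floor length, F, the Q charged per X charged, 833. It assumes that each X gives two radicals and that these join into one chain. The length is then F times the share of Q reacted, divided by the share of X spent. The earlier runs do not show the number of chains, so I committed to no length of my own, but to Tuesday's being longer and both lying above F.

The forecast chose Tuesday's, with 1600 (500 to 8000) for Saturday's and 3000 (800 to 15000) for Tuesday's, and said “The floor is about 400 units”. My floor differs from its 400.

The flasks gave 1020 on Saturday's and 1430 on Tuesday's, so Tuesday's ended longer.

    2 E → L (k = 3.00 × 10⁶ M⁻¹ s⁻¹)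
    Q + J → E + D (k = 9.40 × 10⁵ M⁻¹ s⁻¹)
    Q + E → D + E, rate k3*[E]*[Q] (k = 2.40 × 10⁵ M⁻¹ s⁻¹)
    X → 2 J (k = 0.0140 s⁻¹)

In Saturday's flask, half of the turnover of the step from Q to D up to 2.00 min was done by 0.154 min, earlier than the 0.83 min half-life of X by its breakdown into J. At Tuesday's stop at 1.00 min, Q stood at 2.0% of its charge and X at 43% of its own. The rule with F gives 1440 for Tuesday's and 1020 for Saturday's. Saturday's charge, read at 8.0 min, held 0.12% of its X and 0.00226 mM of J. Taking that J from the radicals gives 876, and that flask's length was 876.

(The data are calculated with constants of no real substance.)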